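## The problem

Compound 20 is an unsymmetrical biflavone with no stereocentre. Unit 1, a 5-hydroxy-7-methoxyflavone with a 4-methoxyphenyl ring B, is bound through the oxygen on C8 to C4' of ring B of unit 2, a 5,7-dihydroxyflavone. Every selectivity question is therefore regiochemical.

Ring A of unit 1 carries four oxygens (O1 on C8a, O5, O7 and the ether oxygen on C8) and one hydrogen (C6). The ether oxygen is flanked on both sides, so the diaryl ether is best made early, on simple benzene rings, and not between two finished flavones.

Ring C of unit 1 must be fused with O1 next to C8 and the carbonyl next to C5. The other fusion gives the 6-aryloxy isomer, which is also where acid-induced opening and reclosure of an 8-substituted 5-hydroxyflavone leads. Strong hot acid must therefore be avoided once O5 is free.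

Of the five phenolic oxygens, O7 and O4' of unit 1 end as methyl ethers and O5, O5'' and O7'' as free hydroxyls. This asks for protecting groups that leave together under neutral conditions.

The chromone rings can be opened at C2 by hydroxide and other hard nucleophiles, the oxygen-rich rings are sensitive to oxidants, and an iodide on such a ring does not tolerate hot acid or light for long.

The feature that makes the key step possible is the triad C8a–C4a–C5 of unit 1. With a free hydroxyl on C8a, iodine on C4a and a benzyl ether on C5, an acyl group built on C4a can be captured by one oxygen only. The benzene precursor of this triad, resorcinol 9, is symmetric, so the iodine has only one kind of position to enter.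

## Retrosynthesis

**20 from 19.** The three O–benzyl bonds on O5, O5'' and O7'' are cut last. Benzyl is chosen because hydrogenolysis is neutral: it leaves the two methyl ethers alone and gives the acid-driven isomerisation of the 8-aryloxy-5-hydroxyflavone no chance. The precursor 19 is the complete carbon skeleton, and the last step only has to spare the two chromone double bonds.

**19 from 16 and 17 through 18.** Ring C of unit 2 is opened at O1''–C2'' (cyclodehydration of diketone 18) and then at C2''–C3'' (crossed Claisen condensation of ester 16 with acetophenone 17). Cutting the diaryl ether here instead would leave the most hindered bond for the end, between two complete flavones. A chalcone route would need an aldehyde and an oxidative ring closure in the presence of the electron-rich unit 1. The ester route brings in the whole ring A of unit 2 as catalogue compound 17. The condensation must make the enolate acylate the ester without attacking C2 of the chromone in 16.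

**16 from 15.** The O7–methyl bond is cut. The methyl group is put on after ring C is closed because the ring-closure precursor must carry two equivalent hydroxyls; at the stage of 15 the hydroxyl on C7 is the only free one.

**15 from 10, 11 and 12 (key disconnection).** Ring C of unit 1 is cut at C4a–C4, C4–C3 and O1–C2, giving iodophenol 10, carbon monoxide 11 and alkyne 12. Ynone 13 and its diethylamine adduct 14 lie on the way. The neighbouring cut, C-acylation of the tetra-oxygenated ring followed by a Baker–Venkataraman sequence, would need a Lewis acid next to a benzyl ether and would fix the position of the carbon less firmly. The iodide places C4 exactly, and 12 brings ring B with its methoxy group. The forward step must take up CO before the alkyne couples and must close in the six-membered mode.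

**10 from 9.** The C–I bond is cut. Resorcinol 9 has two equivalent free ring positions, each ortho to one hydroxyl, para to the other and ortho to the benzyloxy group. Mono-iodination can therefore give 10 only, and what has to be controlled is a second iodination.

**9 from 8, 7, 5, 4 and 3.** The two hydroxyls of 9 are revealed from the bis-MOM ether 8, which comes from phenol 7 by benzylation. The C–O bond of 7 goes back to the formyl group of 5 through a Baeyer–Villiger oxidation (formate 6). The formyl group of syringaldehyde is thus a masked hydroxyl exactly para to the ether oxygen. The methyl ethers of 3 are exchanged for MOM groups (3 to 4 to 5) because methyl ethers cannot be removed later beside a benzyl ether, whereas MOM leaves with dilute acid.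

**3 from 1 and 2.** The diaryl ether C–O bond is cut to syringaldehyde 1 and methyl 4-fluorobenzoate 2. The ester activates the fluoride for substitution and later serves as the acyl donor for unit 2. Both partners are simple, and the hindered ether is made in the first step.

## Roads not taken

**Alternative 1: carbonyl-directed hydroxylation of both C5 positions at the end.**
- Cut: the two C5–O bonds, leading back to the 5,5''-dideoxy biflavone A2 with O7'' as an acetate.
- Forward step: [RuCl2(p-cymene)]2 with PhI(OCOCF3)2 in trifluoroacetic acid and its anhydride. Each C4 carbonyl directs cyclometalation by divalent ruthenium to its peri C–H bond, oxidation and C–O reductive elimination give the trifluoroacetates, and hydrolysis gives A1. Removal of the acetyl group then gives 20.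
- Merits: both rings A come from cheaper, less oxygenated precursors, O5 needs no protecting group, and the sequence would probably be shorter than the chosen one. In step economy and protecting-group count this road is better.
- Weak points: two directed oxidations must both go to completion on one molecule. A trivalent iodine oxidant in strong acid meets a 4-methoxyphenyl ring, a diaryl ether and the 7-methoxy-8-aryloxy ring, all prone to one-electron oxidation. The strongly acidic medium acts on an 8-aryloxy-5-hydroxyflavone as soon as it forms, which invites the ring-opening isomerisation.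
- Comparison: the chosen plan sets against the shorter route that every oxygen is in place from the first intermediate and that no oxidant is used once the electron-rich biflavone exists (the only oxidations are on aldehyde 5 and resorcinol 9).

**Alternative 2: ring A of unit 1 by cycloaddition onto a pyranone.**
- Cut: C8–C8a and C4a–C5, giving 5-bromo-2-(4-methoxyphenyl)pyran-4-one A4 and the aryloxy-substituted vinylketene silyl acetal A5.
- Forward step: the nucleophilic terminus of A5 (the carbon bearing the aryloxy group) attacks C6 of A4, the ketene acetal carbon bonds to the brominated carbon, and loss of HBr and methanol aromatises the adduct to A3.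
- Merits: A3 would have O5 free, O7 methylated and the aryloxy group on C8, all fixed by the polarity of the diene. There is no iodination, no CO and no protecting-group exchange on ring A. If it worked, it would be more convergent and shorter than the chosen plan.
- Weak points: a monocyclic 4-pyranone is a weak dienophile, unlike the halogenated quinones on which this type of diene is established. A5 is a highly oxygenated, hydrolytically labile diene that must itself be made in several steps. The tert-butyl ester of A3 is a poor Claisen acceptor, so unit 2 would need ester cleavage and an acylation–rearrangement sequence on a substrate with a free O5 hydroxyl.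
- Comparison: the chosen plan is longer but rests on a ring closure with close precedent for ortho-iodophenols, and its regiochemistry is carried by substrate symmetry and not by an untested cycloaddition.

**Alternative 3: anodic closure of ring C of unit 1 at a C–H bond.**
- Cut: the C8a–O1 bond, leading back to diketone A7, in which C8a still carries hydrogen.
- Forward step: anodic oxidation of the enolised diketone on the electron-rich ring lets the enol oxygen attack C8a with loss of two electrons and two protons, giving A6.
- Merits: no halogen, no palladium and no CO. The ring A precursor needs neither the MOM detour nor an iodination, so the early part would be clearly shorter than in the chosen plan.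
- Weak points: the carbon ortho to the acyl group on the other side carries a methoxy group, and ipso attack there with loss of methanol would give the isomeric fusion. The product and its 4-methoxyphenyl ring are as easily oxidised as the substrate. The activated methylene of the diketone can be oxidised or dimerised. A6 has both O5 and O7 methylated, so a selective O5 demethylation must follow.
- Comparison: the chosen plan pays with more steps before ring closure but removes the regiochemical question altogether, since the iodine marks C4a and only one hydroxyl can reach the acyl group.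

Key step: step 8

Assumption: 1-[2,4-bis(benzyloxy)-6-hydroxyphenyl]ethanone (17), the usual dibenzyl ether of 2,4,6-trihydroxyacetophenone, is taken to be a catalogue compound.

## Route

Step 1
Reactants: 1 syringaldehyde (4-hydroxy-3,5-dimethoxybenzaldehyde); 2 methyl 4-fluorobenzoate
Product: 3 methyl 4-(4-formyl-2,6-dimethoxyphenoxy)benzoate
Conditions: K2CO3, DMSO, 130 °C
Reagents that add atoms: none
Why: Nucleophilic aromatic substitution (addition–elimination): the phenoxide of 1 displaces fluoride para to the ester, which stabilises the Meisenheimer intermediate; aldehyde and ester are inert to carbonate in dry DMSO.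

Step 2
Reactants: 3 methyl 4-(4-formyl-2,6-dimethoxyphenoxy)benzoate
Product: 4 methyl 4-(4-formyl-2,6-dihydroxyphenoxy)benzoate
Conditions: BBr3, CH2Cl2, −78 to 0 °C; then ice-water
Reagents that add atoms: none
Why: Lewis-acid cleavage of aryl methyl ethers: BBr3 binds each methoxy oxygen and bromide removes the methyl group by SN2; the diaryl ether offers no alkyl carbon, and the methyl ester and aldehyde should survive at low temperature.

Step 3
Reactants: 4 methyl 4-(4-formyl-2,6-dihydroxyphenoxy)benzoate
Product: 5 methyl 4-[4-formyl-2,6-bis(methoxymethoxy)phenoxy]benzoate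
Conditions: MOMCl, i-Pr2NEt, CH2Cl2, 0 °C to rt
Reagents that add atoms: chloromethyl methyl ether (MOMCl), COCCl
Why: O-alkylation of both phenols to MOM acetals with a hindered amine base; MOM withstands the peracid, the carbonate and the benzylation to come and later leaves with dilute acid that does not touch a benzyl ether.

Step 4
Reactants: 5 methyl 4-[4-formyl-2,6-bis(methoxymethoxy)phenoxy]benzoate
Product: 7 methyl 4-[4-hydroxy-2,6-bis(methoxymethoxy)phenoxy]benzoate, via aryl formate 6 (not isolated)
Conditions: mCPBA, CH2Cl2, rt; aq. Na2S2O3/NaHCO3 wash; then K2CO3 (cat.), MeOH, rt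
Reagents that add atoms: 3-chloroperoxybenzoic acid (mCPBA), OOC(=O)c1cccc(Cl)c1
Why: Baeyer–Villiger (Dakin-type) oxidation: the peracid adduct of the aldehyde rearranges with migration of the aryl group, which the para aryloxy oxygen makes electron-rich enough, to give formate 6; this is methanolysed under mild base, and the MOM acetals and methyl ester are inert to both operations.

Step 5
Reactants: 7 methyl 4-[4-hydroxy-2,6-bis(methoxymethoxy)phenoxy]benzoate
Product: 8 methyl 4-[4-(benzyloxy)-2,6-bis(methoxymethoxy)phenoxy]benzoate
Conditions: BnBr, K2CO3, DMF, rt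
Reagents that add atoms: benzyl bromide, BrCc1ccccc1
Why: Williamson ether synthesis on the only free phenol; it places the benzyl group on the oxygen that becomes O5 of unit 1.

Step 6
Reactants: 8 methyl 4-[4-(benzyloxy)-2,6-bis(methoxymethoxy)phenoxy]benzoate
Product: 9 methyl 4-[4-(benzyloxy)-2,6-dihydroxyphenoxy]benzoate
Conditions: HCl (cat.), MeOH, 40 °C
Reagents that add atoms: none
Why: Acid-catalysed methanolysis of the two MOM acetals; the benzyl ether is stable, the methyl ester can only exchange with methanol, and the product is the symmetric resorcinol.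

Step 7
Reactants: 9 methyl 4-[4-(benzyloxy)-2,6-dihydroxyphenoxy]benzoate
Product: 10 methyl 4-[4-(benzyloxy)-2,6-dihydroxy-3-iodophenoxy]benzoate
Conditions: NIS (1.0 equiv), MeCN, −20 to 0 °C, dark
Reagents that add atoms: N-iodosuccinimide, O=C1CCC(=O)N1I
Why: Electrophilic aromatic iodination of a resorcinol: the two free ring positions are equivalent by symmetry, so only one mono-iodide can form, and one equivalent of NIS at low temperature is meant to hold back a second iodination.

Step 8
Reactants: 10 methyl 4-[4-(benzyloxy)-2,6-dihydroxy-3-iodophenoxy]benzoate; 11 carbon monoxide; 12 4-ethynylanisole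
Product: 15 methyl 4-{[5-(benzyloxy)-7-hydroxy-2-(4-methoxyphenyl)-4-oxo-4H-chromen-8-yl]oxy}benzoate, via ynone 13 (not isolated), via enaminone 14 (not isolated)
Conditions: PdCl2(PPh3)2 (5 mol %), CO (10 bar), Et2NH, DMF, 90 °C
Reagents that add atoms: none
Why: This is the palladium-catalysed carbonylative Sonogashira coupling of an ortho-iodophenol with a terminal alkyne and cyclisation in the same flask, a known entry to flavones. Zerovalent palladium formed from PdCl2(PPh3)2 inserts into the C–I bond of 10, CO inserts to give an aroyl complex of divalent palladium, and the acetylide formed from 12 and the amine is transferred and reductively eliminated, which forms C4a–C4 and C4–C3 in ynone 13. Diethylamine adds to the triple bond of 13 to give enaminone 14, and the hydroxyl on C8a replaces the amine by addition–elimination at the β-carbon, forming O1–C2; ring C thus closes in the 6-endo mode (6-endo-dig counted on the ynone, 6-endo-trig on the enaminone). No stereocentre is formed. Three selectivities are needed: CO uptake before alkynylation, favoured by CO pressure, by leaving out CuI and by the two ortho substituents, which favour migratory insertion; 6-endo over 5-exo closure to an aurone, secured by the amine relay; and closure through the right oxygen, secured by the substrate, since O5 is benzylated and the second free hydroxyl is para to the acyl carbon. The methyl ester, benzyl ether and diaryl ether should be inert under these conditions.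

Step 9
Reactants: 15 methyl 4-{[5-(benzyloxy)-7-hydroxy-2-(4-methoxyphenyl)-4-oxo-4H-chromen-8-yl]oxy}benzoate
Product: 16 methyl 4-{[5-(benzyloxy)-7-methoxy-2-(4-methoxyphenyl)-4-oxo-4H-chromen-8-yl]oxy}benzoate
Conditions: MeI, K2CO3, acetone, 50 °C
Reagents that add atoms: iodomethane, CI
Why: Williamson methylation of the only free phenol, the hydroxyl on C7; O5 stays benzylated and the chromone is stable to carbonate.

Step 10
Reactants: 16 methyl 4-{[5-(benzyloxy)-7-methoxy-2-(4-methoxyphenyl)-4-oxo-4H-chromen-8-yl]oxy}benzoate; 17 1-[2,4-bis(benzyloxy)-6-hydroxyphenyl]ethanone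
Product: 18 1-[2,4-bis(benzyloxy)-6-hydroxyphenyl]-3-(4-{[5-(benzyloxy)-7-methoxy-2-(4-methoxyphenyl)-4-oxo-4H-chromen-8-yl]oxy}phenyl)propane-1,3-dione
Conditions: LiN(SiMe3)2 (4 equiv), THF, −78 °C to rt, then 50 °C; then 1 M HCl
Reagents that add atoms: none
Why: Crossed Claisen condensation: the phenoxide–enolate dianion of 17 adds to the methyl ester of 16, methoxide leaves, and deprotonation of the diketone draws the equilibrium forward; the non-nucleophilic amide base is chosen to spare C2 of the chromone.

Step 11
Reactants: 18 1-[2,4-bis(benzyloxy)-6-hydroxyphenyl]-3-(4-{[5-(benzyloxy)-7-methoxy-2-(4-methoxyphenyl)-4-oxo-4H-chromen-8-yl]oxy}phenyl)propane-1,3-dione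
Product: 19 5-(benzyloxy)-8-{4-[5,7-bis(benzyloxy)-4-oxo-4H-chromen-2-yl]phenoxy}-7-methoxy-2-(4-methoxyphenyl)-4H-chromen-4-one
Conditions: p-TsOH·H2O (20 mol %), toluene, 100 °C
Reagents that add atoms: none
Why: Acid-catalysed cyclodehydration of a 2-hydroxyaryl 1,3-diketone, the standard closure to a flavone: the ortho hydroxyl adds to the distal carbonyl and water is lost; with O5 of unit 1 still benzylated, the acid has no path to the ring-opening isomerisation.

Step 12
Reactants: 19 5-(benzyloxy)-8-{4-[5,7-bis(benzyloxy)-4-oxo-4H-chromen-2-yl]phenoxy}-7-methoxy-2-(4-methoxyphenyl)-4H-chromen-4-one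
Product: 20 5-hydroxy-8-[4-(5,7-dihydroxy-4-oxo-4H-chromen-2-yl)phenoxy]-7-methoxy-2-(4-methoxyphenyl)-4H-chromen-4-one (CNP0259871.0)
Conditions: H2 (1 atm), 10% Pd/C, THF–MeOH, rt
Reagents that add atoms: none
Why: Catalytic hydrogenolysis of the three aryl benzyl ethers under neutral conditions; the methyl ethers, the diaryl ether and the chromone double bonds (vinylogous esters) are expected to be retained.

## Compound list

1 | syringaldehyde (4-hydroxy-3,5-dimethoxybenzaldehyde) | COc1cc(C=O)cc(OC)c1O | starting material
2 | methyl 4-fluorobenzoate | COC(=O)c1ccc(F)cc1 | starting material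
3 | methyl 4-(4-formyl-2,6-dimethoxyphenoxy)benzoate | COC(=O)c1ccc(Oc2c(OC)cc(C=O)cc2OC)cc1 | intermediate
4 | methyl 4-(4-formyl-2,6-dihydroxyphenoxy)benzoate | COC(=O)c1ccc(Oc2c(O)cc(C=O)cc2O)cc1 | intermediate
5 | methyl 4-[4-formyl-2,6-bis(methoxymethoxy)phenoxy]benzoate | COCOc1cc(C=O)cc(OCOC)c1Oc1ccc(C(=O)OC)cc1 | intermediate
6 | methyl 4-[4-(formyloxy)-2,6-bis(methoxymethoxy)phenoxy]benzoate (aryl formate, not isolated) | COCOc1cc(OC=O)cc(OCOC)c1Oc1ccc(C(=O)OC)cc1 | intermediate
7 | methyl 4-[4-hydroxy-2,6-bis(methoxymethoxy)phenoxy]benzoate | COCOc1cc(O)cc(OCOC)c1Oc1ccc(C(=O)OC)cc1 | intermediate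
8 | methyl 4-[4-(benzyloxy)-2,6-bis(methoxymethoxy)phenoxy]benzoate | COCOc1cc(OCc2ccccc2)cc(OCOC)c1Oc1ccc(C(=O)OC)cc1 | intermediate
9 | methyl 4-[4-(benzyloxy)-2,6-dihydroxyphenoxy]benzoate | COC(=O)c1ccc(Oc2c(O)cc(OCc3ccccc3)cc2O)cc1 | intermediate
10 | methyl 4-[4-(benzyloxy)-2,6-dihydroxy-3-iodophenoxy]benzoate | COC(=O)c1ccc(Oc2c(O)cc(OCc3ccccc3)c(I)c2O)cc1 | intermediate
11 | carbon monoxide | [C-]#[O+] | starting material
12 | 4-ethynylanisole (1-ethynyl-4-methoxybenzene) | C#Cc1ccc(OC)cc1 | starting material
13 | methyl 4-{4-(benzyloxy)-2,6-dihydroxy-3-[3-(4-methoxyphenyl)prop-2-ynoyl]phenoxy}benzoate (ynone, not isolated) | COC(=O)c1ccc(Oc2c(O)cc(OCc3ccccc3)c(C(=O)C#Cc3ccc(OC)cc3)c2O)cc1 | intermediate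
14 | methyl 4-{4-(benzyloxy)-3-[(2E)-3-(diethylamino)-3-(4-methoxyphenyl)prop-2-enoyl]-2,6-dihydroxyphenoxy}benzoate (enaminone, not isolated) | COC(=O)c1ccc(Oc2c(O)cc(OCc3ccccc3)c(C(=O)/C=C(/N(CC)CC)c3ccc(OC)cc3)c2O)cc1 | intermediate
15 | methyl 4-{[5-(benzyloxy)-7-hydroxy-2-(4-methoxyphenyl)-4-oxo-4H-chromen-8-yl]oxy}benzoate | COc1ccc(-c2cc(=O)c3c(OCc4ccccc4)cc(O)c(Oc4ccc(C(=O)OC)cc4)c3o2)cc1 | intermediate
16 | methyl 4-{[5-(benzyloxy)-7-methoxy-2-(4-methoxyphenyl)-4-oxo-4H-chromen-8-yl]oxy}benzoate | COc1ccc(-c2cc(=O)c3c(OCc4ccccc4)cc(OC)c(Oc4ccc(C(=O)OC)cc4)c3o2)cc1 | intermediate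
17 | 1-[2,4-bis(benzyloxy)-6-hydroxyphenyl]ethanone | CC(=O)c1c(O)cc(OCc2ccccc2)cc1OCc1ccccc1 | starting material
18 | 1-[2,4-bis(benzyloxy)-6-hydroxyphenyl]-3-(4-{[5-(benzyloxy)-7-methoxy-2-(4-methoxyphenyl)-4-oxo-4H-chromen-8-yl]oxy}phenyl)propane-1,3-dione | COc1ccc(-c2cc(=O)c3c(OCc4ccccc4)cc(OC)c(Oc4ccc(C(=O)CC(=O)c5c(O)cc(OCc6ccccc6)cc5OCc5ccccc5)cc4)c3o2)cc1 | intermediate
19 | 5-(benzyloxy)-8-{4-[5,7-bis(benzyloxy)-4-oxo-4H-chromen-2-yl]phenoxy}-7-methoxy-2-(4-methoxyphenyl)-4H-chromen-4-one | COc1ccc(-c2cc(=O)c3c(OCc4ccccc4)cc(OC)c(Oc4ccc(-c5cc(=O)c6c(OCc7ccccc7)cc(OCc7ccccc7)cc6o5)cc4)c3o2)cc1 | intermediate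
20 | 5-hydroxy-8-[4-(5,7-dihydroxy-4-oxo-4H-chromen-2-yl)phenoxy]-7-methoxy-2-(4-methoxyphenyl)-4H-chromen-4-one (CNP0259871.0) | COc1ccc(-c2cc(=O)c3c(O)cc(OC)c(Oc4ccc(-c5cc(=O)c6c(O)cc(O)cc6o5)cc4)c3o2)cc1 | target

## Step count and risks

Total step count: 12. Longest linear sequence: 12 steps, from 1 to 20; compounds 2, 11, 12 and 17 enter as catalogue compounds.

**Step 8 (key step).** The aryl palladium may couple with the alkyne before CO is taken up, which leads on to a benzofuran. The acyl palladium may be captured by diethylamine or by a phenoxide of a second molecule. The hindered, electron-rich aryl palladium may lose iodine reductively, or the ynone may close 5-exo.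
Fallback, from 10 back to 15: both hydroxyls of 10 are acetylated (Ac2O, pyridine) to methyl 4-[2,6-bis(acetyloxy)-4-(benzyloxy)-3-iodophenoxy]benzoate F3. Carbonylative Sonogashira coupling of F3 with 11 and 12 (PdCl2(PPh3)2, Et3N, THF, CO 1 bar, rt to 40 °C) then runs with no phenoxide and no secondary amine in the flask and is stopped at methyl 4-{2,6-bis(acetyloxy)-4-(benzyloxy)-3-[3-(4-methoxyphenyl)prop-2-ynoyl]phenoxy}benzoate F4. In a separate operation Et2NH in EtOH removes both acetyl groups from F4 and closes ring C by the same amine relay, which gives 15.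

**Step 1.** The substitution may be slow, because the phenoxide of 1 is hindered and weakened by its para formyl group and the fluoride is only moderately activated. At the temperature needed, the phenoxide may also take a methyl group from the ester.
Fallback, from 1 back to 3: methyl 4-iodobenzoate is converted in one pot (mCPBA, TsOH·H2O, MeCN; then 1,3,5-trimethoxybenzene) into [4-(methoxycarbonyl)phenyl](2,4,6-trimethoxyphenyl)iodonium tosylate F1. F1 arylates the phenoxide of 1 (K2CO3, MeCN, 55 °C) by ligand coupling at iodine, a process that tolerates two ortho substituents and needs no activating group, and gives 3.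

**Step 7.** A second iodination is barely slower than the first, so over-iodination and oxidative degradation of the electron-rich resorcinol are the likely losses.
Fallback, from 8 back to 10: the iodine is introduced before the MOM groups are removed. Treating 8 with NIS in MeCN at rt gives methyl 4-[4-(benzyloxy)-3-iodo-2,6-bis(methoxymethoxy)phenoxy]benzoate F2. In the ether series the first iodine twists its two alkoxy neighbours out of conjugation and so slows the second substitution. Dilute HCl in MeOH at rt, kept mild to spare the iodide, then gives 10.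

**Step 10.** The para-oxygenated ester is a sluggish acyl acceptor, so condensation may be incomplete. The enolate may also add to C2 of the chromone in 16 and open it.
Fallback, from 16 back to 18: the ester is saponified (LiOH, THF–H2O, rt) to 4-{[5-(benzyloxy)-7-methoxy-2-(4-methoxyphenyl)-4-oxo-4H-chromen-8-yl]oxy}benzoic acid F5. F5 is esterified with the phenol of 17 (EDC·HCl, DMAP, CH2Cl2) to 2-acetyl-3,5-bis(benzyloxy)phenyl 4-{[5-(benzyloxy)-7-methoxy-2-(4-methoxyphenyl)-4-oxo-4H-chromen-8-yl]oxy}benzoate F6. Baker–Venkataraman rearrangement of F6 (t-BuOK, THF, rt) transfers the aroyl group intramolecularly to the methyl ketone and gives 18.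

**Step 12.** A chromone C2=C3 bond may be over-reduced, and the cleavage may stall when partly debenzylated material falls out of solution.
Fallback, from 19 back to 20: the benzyl ethers are cleaved by Lewis acid instead of hydrogen (BCl3, pentamethylbenzene, CH2Cl2, −78 °C), with pentamethylbenzene trapping the benzyl cations. The methyl ethers are not peri to a carbonyl and should stay. No new compound arises (F0).

## Further compounds

F1 | step 1 | [4-(methoxycarbonyl)phenyl](2,4,6-trimethoxyphenyl)iodonium 4-methylbenzenesulfonate | COC(=O)c1ccc([I+]c2c(OC)cc(OC)cc2OC)cc1.Cc1ccc(S(=O)(=O)[O-])cc1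
F2 | step 7 | methyl 4-[4-(benzyloxy)-3-iodo-2,6-bis(methoxymethoxy)phenoxy]benzoate | COCOc1cc(OCc2ccccc2)c(I)c(OCOC)c1Oc1ccc(C(=O)OC)cc1
F3 | step 8 | methyl 4-[2,6-bis(acetyloxy)-4-(benzyloxy)-3-iodophenoxy]benzoate | COC(=O)c1ccc(Oc2c(OC(C)=O)cc(OCc3ccccc3)c(I)c2OC(C)=O)cc1
F4 | step 8 | methyl 4-{2,6-bis(acetyloxy)-4-(benzyloxy)-3-[3-(4-methoxyphenyl)prop-2-ynoyl]phenoxy}benzoate | COC(=O)c1ccc(Oc2c(OC(C)=O)cc(OCc3ccccc3)c(C(=O)C#Cc3ccc(OC)cc3)c2OC(C)=O)cc1
F5 | step 10 | 4-{[5-(benzyloxy)-7-methoxy-2-(4-methoxyphenyl)-4-oxo-4H-chromen-8-yl]oxy}benzoic acid | COc1ccc(-c2cc(=O)c3c(OCc4ccccc4)cc(OC)c(Oc4ccc(C(=O)O)cc4)c3o2)cc1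
F6 | step 10 | 2-acetyl-3,5-bis(benzyloxy)phenyl 4-{[5-(benzyloxy)-7-methoxy-2-(4-methoxyphenyl)-4-oxo-4H-chromen-8-yl]oxy}benzoate | COc1ccc(-c2cc(=O)c3c(OCc4ccccc4)cc(OC)c(Oc4ccc(C(=O)Oc5cc(OCc6ccccc6)cc(OCc6ccccc6)c5C(C)=O)cc4)c3o2)cc1
F0 | step 12 | none | none
A1 | alternative 1 | 5-hydroxy-2-(4-{[5-hydroxy-7-methoxy-2-(4-methoxyphenyl)-4-oxo-4H-chromen-8-yl]oxy}phenyl)-4-oxo-4H-chromen-7-yl acetate | COc1ccc(-c2cc(=O)c3c(O)cc(OC)c(Oc4ccc(-c5cc(=O)c6c(O)cc(OC(C)=O)cc6o5)cc4)c3o2)cc1
A2 | alternative 1 | 2-(4-{[7-methoxy-2-(4-methoxyphenyl)-4-oxo-4H-chromen-8-yl]oxy}phenyl)-4-oxo-4H-chromen-7-yl acetate | COc1ccc(-c2cc(=O)c3ccc(OC)c(Oc4ccc(-c5cc(=O)c6ccc(OC(C)=O)cc6o5)cc4)c3o2)cc1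
A3 | alternative 2 | tert-butyl 4-{[5-hydroxy-7-methoxy-2-(4-methoxyphenyl)-4-oxo-4H-chromen-8-yl]oxy}benzoate | COc1ccc(-c2cc(=O)c3c(O)cc(OC)c(Oc4ccc(C(=O)OC(C)(C)C)cc4)c3o2)cc1
A4 | alternative 2 | 5-bromo-2-(4-methoxyphenyl)-4H-pyran-4-one | COc1ccc(-c2cc(=O)c(Br)co2)cc1
A5 | alternative 2 | tert-butyl 4-{[2,4-dimethoxy-4-(trimethylsilyloxy)buta-1,3-dien-1-yl]oxy}benzoate (mixture of double-bond isomers) | COC(=CC(OC)=COc1ccc(C(=O)OC(C)(C)C)cc1)O[Si](C)(C)C
A6 | alternative 3 | methyl 4-{[5,7-dimethoxy-2-(4-methoxyphenyl)-4-oxo-4H-chromen-8-yl]oxy}benzoate | COC(=O)c1ccc(Oc2c(OC)cc(OC)c3c2oc(-c2ccc(OC)cc2)cc3=O)cc1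
A7 | alternative 3 | methyl 4-{2,4-dimethoxy-5-[3-(4-methoxyphenyl)-3-oxopropanoyl]phenoxy}benzoate | COC(=O)c1ccc(Oc2cc(C(=O)CC(=O)c3ccc(OC)cc3)c(OC)cc2OC)cc1
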